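**Retrosynthetic overview**
1. The last disconnection cuts the aryl–acyl bond C7–C(=O) and the phenolic C6–O bond together. This leads back to a C6≡C7 aryne of the complete terpene–dihydrobenzofuran core and free (E)-4-methoxycinnamic acid, the aryne formally inserting into the C–O bond of the acid.
2. The feature that makes this possible is the o-hydroxyaryl ketone array O–C6–C7–C(=O) of the benzene ring. It lies next to the dihydrofuran oxygen on C7a, which polarises the aryne so that O goes to C6 and the acyl group to C7. A C7-SiMe3/C6-OTf pair stands in for OH and acyl until the end.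
3. Dihydrofuran ring: C1–C3a comes from Pd γ-arylation of (−)-aristolone with a bromide made from C2-symmetric 5-methoxyresorcinol, and C10–O from a 5-exo oxa-Michael closure. C9 is then oxidised to give the 8,9-dione.
4. Aristolone: ring A comes from (R)-pulegone (C4), ring B from a Robinson annulation (C5), and the cyclopropane from sulfonium isopropylide addition to the cross-conjugated dienone (C6, C7).
5. Order of ring formation: A (chiral pool), then B, then the cyclopropane, then the benzene ring is brought in, then the dihydrofuran. A pyranone ring appears only transiently in the last step.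

Key step: step 13

Remark on the chemistry: terpene carbons carry aristolane numbers (C1–C15) and arene carbons carry benzofuran numbers (C3a, C4–C7, C7a). Compounds 2, 3, 13 and 14 are carried as epimer mixtures at a centre that is later planarised or equilibrated, so that centre is left open in their SMILES.

**Step 1**
Reactants: 1 (R)-(+)-pulegone
Product: 2 (5R)-5,6-dimethyl-2-(propan-2-ylidene)cyclohexan-1-one (C6 epimers)
Conditions: LDA, THF, −78 °C; MeI, −78 to 0 °C
Reagents that add atoms: methyl iodide, CI
Why: Kinetic deprotonation should give the cross-conjugated α′-enolate, which is methylated at C6 (enolate alkylation); the new centre is planarised again in step 3 and the C5 (R) centre is untouched.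

**Step 2**
Reactants: 2 (5R)-5,6-dimethyl-2-(propan-2-ylidene)cyclohexan-1-one
Product: 3 (3R)-2,3-dimethylcyclohexan-1-one (C2 epimers)
Conditions: 6 M aq. HCl, reflux, acetone distilled off
Reagents that add atoms: none
Why: Acid-catalysed conjugate hydration of the isopropylidene enone followed by retro-aldol cleavage removes acetone; the methyl-bearing centre is β to the carbonyl and cannot epimerise.

**Step 3**
Reactants: 3 (3R)-2,3-dimethylcyclohexan-1-one; 4 methyl vinyl ketone
Product: 6 (4aS,5R)-4a,5-dimethyl-4,4a,5,6,7,8-hexahydronaphthalen-2(3H)-one, via Michael adduct 5 (not isolated)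
Conditions: H2SO4 (cat.), toluene, reflux, Dean–Stark
Reagents that add atoms: none
Why: In this acid-catalysed Robinson annulation the more substituted enol adds to the enone on the face anti to the neighbouring methyl group, which sets C5 with the two methyl groups cis, and aldol condensation then closes ring B.

**Step 4**
Reactants: 6 (4aS,5R)-4a,5-dimethyl-4,4a,5,6,7,8-hexahydronaphthalen-2(3H)-one
Product: 7 (4aR,5R)-4a,5-dimethyl-5,6,7,8-tetrahydronaphthalen-2(4aH)-one
Conditions: DDQ, 1,4-dioxane, reflux
Reagents that add atoms: none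
Why: Under neutral conditions, DDQ dehydrogenation of a 4-en-3-one-type enone proceeds through the α′-enol and should give the cross-conjugated dienone (new C6=C7 bond); no stereocentre is touched.

**Step 5**
Reactants: 7 (4aR,5R)-4a,5-dimethyl-5,6,7,8-tetrahydronaphthalen-2(4aH)-one
Product: 8 (−)-aristolone, (1aR,7R,7aR,7bS)-1,1,7,7a-tetramethyl-1,1a,4,5,6,7,7a,7b-octahydro-2H-cyclopropa[a]naphthalen-2-one
Conditions: i-PrSPh2 BF4, LDA, DME, −78 to −20 °C
Reagents that add atoms: isopropyldiphenylsulfonium tetrafluoroborate, CC(C)[S+](c1ccccc1)c1ccccc1.F[B-](F)(F)F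
Why: In this Corey–Chaykovsky-type gem-dimethylcyclopropanation the ylide adds to C6 of the less substituted enone arm on the face opposite the axial C5 methyl group, and the enolate then closes on the CMe2 carbon, which sets C6 and C7 as a cis-fused cyclopropane trans to that methyl.

**Step 6**
Reactants: 9 5-methoxybenzene-1,3-diol
Product: 10 1-methoxy-3,5-bis(methoxymethoxy)benzene
Conditions: MOMCl, i-Pr2NEt, CH2Cl2, 0 to 23 °C
Reagents that add atoms: chloromethyl methyl ether, COCCl
Why: O-alkylation of both phenols gives acetal groups that protect the phenols and also direct the two metalations that follow.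

**Step 7**
Reactants: 10 1-methoxy-3,5-bis(methoxymethoxy)benzene
Product: 11 [4-methoxy-2,6-bis(methoxymethoxy)phenyl]trimethylsilane
Conditions: n-BuLi, THF, 0 °C; TMSCl, −78 to 23 °C
Reagents that add atoms: chlorotrimethylsilane, C[Si](C)(C)Cl
Why: Directed ortho-metalation should take place at the carbon flanked by both OMOM groups (cooperative direction), and silylation there keeps the arene C2-symmetric and marks the future C7.

**Step 8**
Reactants: 11 [4-methoxy-2,6-bis(methoxymethoxy)phenyl]trimethylsilane
Product: 12 [3-bromo-4-methoxy-2,6-bis(methoxymethoxy)phenyl]trimethylsilane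
Conditions: n-BuLi, TMEDA, THF, −20 °C; BrCH2CH2Br, −78 °C
Reagents that add atoms: 1,2-dibromoethane, BrCCBr
Why: A second directed ortho-metalation can only reach the two equivalent C–H positions between OMOM and OMe, and quenching the aryllithium with a Br+ donor avoids the ipso-bromodesilylation that electrophilic bromination would risk.

**Step 9**
Reactants: 8 (−)-aristolone; 12 [3-bromo-4-methoxy-2,6-bis(methoxymethoxy)phenyl]trimethylsilane
Product: 13 1-[6-methoxy-2,4-bis(methoxymethoxy)-3-(trimethylsilyl)phenyl]aristol-9-en-8-one (C1 epimers)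
Conditions: Pd2(dba)3 (cat.), t-Bu3P·HBF4 (cat.), Cs2CO3, toluene, 100 °C
Reagents that add atoms: none
Why: In this Pd-catalysed γ-arylation the only acidic hydrogens of 8 are at C1 (C7–H is cyclopropyl), so the extended enolate forms cleanly and the bulky aryl–Pd species should couple at the less crowded γ-terminus and restore the conjugated enone; the C1 configuration is unimportant because it is equilibrated in step 10.

**Step 10**
Reactants: 13 1-[6-methoxy-2,4-bis(methoxymethoxy)-3-(trimethylsilyl)phenyl]aristol-9-en-8-one
Product: 15 (1R,4R,5R,6S,7R,10S)-keto phenol in which aristolan-8-one is fused through C1–C3a and C10–O to a 6-hydroxy-4-methoxy-7-(trimethylsilyl)-2,3-dihydrobenzofuran, via open resorcinol enone 14 (not isolated)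
Conditions: TMSOTf, 2,2′-bipyridyl, MeCN, 0 to 23 °C; H2O; then DBU (cat.), CH2Cl2, 23 °C
Reagents that add atoms: none
Why: Near-neutral cleavage of the aryl MOM ethers spares the aryl silane and the cyclopropane, and the C7a phenol then closes on C10 by a 5-exo-trig oxa-Michael addition; C10 should be attacked on the face that bears the C5 methyl, because the other face is roofed by the endo methyl of the cyclopropane (as in 3-carene) and 4a-methyl octalones take hetero-nucleophiles to give the cis-fused product, while C1 equilibrates through the extended enolate so that only the epimer able to reach that face cyclises, giving the cis ring fusion.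

**Step 11**
Reactants: 15 keto phenol
Product: 16 C6 aryl triflate of 15
Conditions: Tf2O, pyridine, CH2Cl2, −78 to 0 °C
Reagents that add atoms: trifluoromethanesulfonic anhydride, O=S(=O)(OS(=O)(=O)C(F)(F)F)C(F)(F)F
Why: O-sulfonylation of the single free phenol under non-equilibrating conditions completes the o-silylaryl triflate and makes the arene electron-poorer for the oxidation that follows.

**Step 12**
Reactants: 16 C6 aryl triflate
Product: 17 (1R,4R,5R,6S,7R,10S)-8,9-dione bearing C7-SiMe3 and C6-OTf
Conditions: SeO2, 1,4-dioxane–H2O, 100 °C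
Reagents that add atoms: selenium dioxide, O=[Se]=O
Why: The ketone can enolise only toward C9, so the Riley oxidation should convert that methylene, which lies next to a quaternary carbon as in camphor, into the non-enolisable 1,2-diketone; this also locks the C10–O bond against retro-oxa-Michael opening.

**Step 13**
Reactants: 17 silyl triflate 8,9-dione; 18 (E)-4-methoxycinnamic acid
Product: 21 target CNP0121765.1, via aryne 19 (not isolated), via flavanone 20 (not isolated)
Conditions: CsF, 4 Å MS, THF, 125 °C (sealed tube); then DBU, THF, 23 °C; cold aq. citric acid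
Reagents that add atoms: none
Why: Fluoride removes the C7 silyl group and expels the C6 triflate to give aryne 19, the cesium carboxylate of 18 adds through oxygen to C6, and the C7 aryl anion so formed attacks the adjacent ester carbonyl through a four-membered transition state (anionic Fries-type 1,3 O→C acyl shift), so that the C7–C(=O) bond and the C6–O bond are made in one operation. The closest known reaction type is the fluoride-induced intermolecular C–O insertion of arynes into carboxylic acids, which gives o-hydroxyaryl ketones and, with α,β-unsaturated acids, their oxa-Michael isomers. The only ring closed is the temporary pyranone ring of flavanone 20 (reversible 6-endo-trig oxa-Michael addition of the new C6 phenoxide to the enone), which DBU reopens by E1cB elimination because the chelated chalcone phenoxide is the thermodynamic sink, and a cold acidic quench then delivers 21. No permanent stereocentre is created, the six existing ones lie away from any acidic site (the 8,9-dione has no enolisable hydrogen apart from the cyclopropyl C7–H), and ring opening returns the more stable E-enone. The step needs regioselectivity (O to C6, acyl to C7), and this is secured by the dihydrofuran oxygen on C7a, whose inductive pull distorts the aryne so that nucleophiles attack the remote carbon C6 and the charge develops at C7, as in 3-alkoxybenzynes. It also needs 1,2- rather than 1,4-attack of the aryl anion, which the close contact with the ester carbonyl and the hardness of the aryl anion should ensure.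

**Compound list**
1 | (R)-(+)-pulegone | C[C@@H]1CCC(=C(C)C)C(=O)C1 | starting material
2 | (5R)-5,6-dimethyl-2-(propan-2-ylidene)cyclohexan-1-one | C[C@@H]1CCC(=C(C)C)C(=O)C1C | intermediate
3 | (3R)-2,3-dimethylcyclohexan-1-one | C[C@@H]1CCCC(=O)C1C | intermediate
4 | methyl vinyl ketone | C=CC(C)=O | starting material
5 | (2S,3R)-2,3-dimethyl-2-(3-oxobutyl)cyclohexan-1-one | CC(=O)CC[C@@]1(C)[C@H](C)CCCC1=O | intermediate
6 | (4aS,5R)-4a,5-dimethyl-4,4a,5,6,7,8-hexahydronaphthalen-2(3H)-one | C12=CC(=O)CC[C@@]1(C)[C@H](C)CCC2 | intermediate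
7 | (4aR,5R)-4a,5-dimethyl-5,6,7,8-tetrahydronaphthalen-2(4aH)-one | C12=CC(=O)C=C[C@@]1(C)[C@H](C)CCC2 | intermediate
8 | (−)-aristolone | C12=CC(=O)[C@@H]3[C@@H](C3(C)C)[C@@]1(C)[C@H](C)CCC2 | intermediate
9 | 5-methoxybenzene-1,3-diol | COc1cc(O)cc(O)c1 | starting material
10 | 1-methoxy-3,5-bis(methoxymethoxy)benzene | COCOc1cc(OC)cc(OCOC)c1 | intermediate
11 | [4-methoxy-2,6-bis(methoxymethoxy)phenyl]trimethylsilane | COCOc1cc(OC)cc(OCOC)c1[Si](C)(C)C | intermediate
12 | [3-bromo-4-methoxy-2,6-bis(methoxymethoxy)phenyl]trimethylsilane | COCOc1cc(OC)c(Br)c(OCOC)c1[Si](C)(C)C | intermediate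
13 | 1-aryl-aristol-9-en-8-one, bis-MOM ether | C12=CC(=O)[C@@H]3[C@@H](C3(C)C)[C@@]1(C)[C@H](C)CCC2c1c(OC)cc(OCOC)c([Si](C)(C)C)c1OCOC | intermediate
14 | open resorcinol enone | C12=CC(=O)[C@@H]3[C@@H](C3(C)C)[C@@]1(C)[C@H](C)CCC2c1c(OC)cc(O)c([Si](C)(C)C)c1O | intermediate
15 | dihydrobenzofuran keto phenol | C[Si](C)(C)c2c(O)cc(OC)c3c2O[C@]24CC(=O)[C@@H]5[C@@H](C5(C)C)[C@@]2(C)[C@H](C)CC[C@H]34 | intermediate
16 | C6 aryl triflate, 8-ketone | C[Si](C)(C)c2c(OS(=O)(=O)C(F)(F)F)cc(OC)c3c2O[C@]24CC(=O)[C@@H]5[C@@H](C5(C)C)[C@@]2(C)[C@H](C)CC[C@H]34 | intermediate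
17 | silyl triflate 8,9-dione | C[Si](C)(C)c2c(OS(=O)(=O)C(F)(F)F)cc(OC)c3c2O[C@]24C(=O)C(=O)[C@@H]5[C@@H](C5(C)C)[C@@]2(C)[C@H](C)CC[C@H]34 | intermediate
18 | (E)-4-methoxycinnamic acid | COc1ccc(/C=C/C(=O)O)cc1 | starting material
19 | C6≡C7 aryne | C2#CC=C(OC)C3=C2O[C@]24C(=O)C(=O)[C@@H]5[C@@H](C5(C)C)[C@@]2(C)[C@H](C)CC[C@H]34 | intermediate
20 | flavanone (epimers at the new O–CH centre) | COc1ccc(C6CC(=O)c2c(O6)cc(OC)c3c2O[C@]24C(=O)C(=O)[C@@H]5[C@@H](C5(C)C)[C@@]2(C)[C@H](C)CC[C@H]34)cc1 | intermediate
21 | CNP0121765.1 | COc1ccc(/C=C/C(=O)c2c(O)cc(OC)c3c2O[C@]24C(=O)C(=O)[C@@H]5[C@@H](C5(C)C)[C@@]2(C)[C@H](C)CC[C@H]34)cc1 | target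

**Step count**
Total step count: 13. Longest linear sequence: 10 (steps 1–5 and 9–13).

**Steps most likely to fail**

**Step 9.**
- What may go wrong: oxidative addition and C–C reductive elimination may be too slow with the di-ortho-substituted, electron-rich bromide. Arylation at the α-carbon or self-condensation of the enolate could then take over.
- Fallback route: from 8 and 12, rejoining at 13.
- Allylic oxidation of 8 at C1 (Pd(OH)2/C, t-BuOOH, K2CO3) would give aristol-9-ene-1,8-dione F1.
- The only enolisable position of F1 (C2) allows conversion into the dienyl triflate F2 (KHMDS, PhNTf2, −78 °C).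
- Bromine–lithium exchange of 12 followed by ZnCl2 would give the arylzinc chloride F3.
- Negishi sp2–sp2 coupling of F2 with F3 (Pd2(dba)3, SPhos) should give the 1-aryl-aristola-1,9-dien-8-one F4.
- 1,6-Conjugate reduction of F4 (Stryker's reagent) and protonation of the extended enolate returns 13.

**Step 13.**
- What may go wrong: the aryl anion may pick up a proton before the acyl shift, so that the reaction stops at O-arylation. It may also add in a conjugate sense, or the diketone may be attacked by base at 125 °C.
- Fallback route: from 17, rejoining at 21; it keeps the aryne but replaces the σ-insertion by a (3+2) cycloaddition at room temperature.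
- Commercial (E)-4-methoxycinnamaldehyde is converted into its oxime F5 (NH2OH·HCl, NaOAc) and then into the hydroximoyl chloride F6 (NCS, DMF).
- Slow addition of F6 to 17 and CsF in MeCN generates the nitrile oxide F7 beside aryne 19.
- Their cycloaddition should give the 3-styryl-1,2-benzisoxazole F8, with O on C6 and C on C7 under the same polarity control.
- Reductive N–O cleavage (Mo(CO)6, MeCN–H2O, 80 °C) gives the o-hydroxyaryl ketimine F9.
- Mild aqueous acid hydrolyses F9 to 21.

**Step 12.**
- What may go wrong: hot, weakly acidic selenous acid may cause protodesilylation at C7, or reversal of the oxa-Michael closure followed by allylic oxidation.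
- Fallback route: from 16, rejoining at 17; it replaces the direct oxidation by a Rubottom sequence under fluoride-free, non-equilibrating conditions.
- Soft enolisation (TMSOTf, Et3N, 0 °C) gives the C8 silyl enol ether F10.
- Epoxidation with dimethyldioxirane at −40 °C and a citric acid work-up give the 9-hydroxy-8-ketone F11 (either C9 epimer).
- Dess–Martin oxidation of F11 gives 17.

**Further compounds**
F1 | step 9 | aristol-9-ene-1,8-dione | C12=CC(=O)[C@@H]3[C@@H](C3(C)C)[C@@]1(C)[C@H](C)CCC2=O
F2 | step 9 | 8-oxoaristola-1,9-dien-1-yl triflate | C12=CC(=O)[C@@H]3[C@@H](C3(C)C)[C@@]1(C)[C@H](C)CC=C2OS(=O)(=O)C(F)(F)F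
F3 | step 9 | [6-methoxy-2,4-bis(methoxymethoxy)-3-(trimethylsilyl)phenyl]zinc chloride | Cl[Zn]c1c(OC)cc(OCOC)c([Si](C)(C)C)c1OCOC
F4 | step 9 | 1-aryl-aristola-1,9-dien-8-one | C12=CC(=O)[C@@H]3[C@@H](C3(C)C)[C@@]1(C)[C@H](C)CC=C2c1c(OC)cc(OCOC)c([Si](C)(C)C)c1OCOC
F5 | step 13 | (E)-4-methoxycinnamaldehyde oxime | COc1ccc(/C=C/C=NO)cc1
F6 | step 13 | (E)-N-hydroxy-3-(4-methoxyphenyl)prop-2-enimidoyl chloride | COc1ccc(/C=C/C(Cl)=NO)cc1
F7 | step 13 | (E)-4-methoxycinnamonitrile oxide | COc1ccc(/C=C/C#[N+][O-])cc1
F8 | step 13 | 3-[(E)-4-methoxystyryl]-1,2-benzisoxazole fused at C6–C7 of the core | COc1ccc(/C=C/c6noc7cc(OC)c3c(c67)O[C@]24C(=O)C(=O)[C@@H]5[C@@H](C5(C)C)[C@@]2(C)[C@H](C)CC[C@H]34)cc1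
F9 | step 13 | o-hydroxyaryl ketimine of 21 | COc1ccc(/C=C/C(=N)c2c(O)cc(OC)c3c2O[C@]24C(=O)C(=O)[C@@H]5[C@@H](C5(C)C)[C@@]2(C)[C@H](C)CC[C@H]34)cc1
F10 | step 12 | C8 trimethylsilyl enol ether of 16 | C[Si](C)(C)c2c(OS(=O)(=O)C(F)(F)F)cc(OC)c3c2O[C@]24C=C(O[Si](C)(C)C)[C@@H]5[C@@H](C5(C)C)[C@@]2(C)[C@H](C)CC[C@H]34
F11 | step 12 | 9-hydroxy-8-ketone | C[Si](C)(C)c2c(OS(=O)(=O)C(F)(F)F)cc(OC)c3c2O[C@]24C(O)C(=O)[C@@H]5[C@@H](C5(C)C)[C@@]2(C)[C@H](C)CC[C@H]34
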